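Compound numbers 1–31 are those of the steps and of the compound list. Stereochemical outcomes are predictions from steric and conformational arguments; nothing in this proposal has been run.

## Analysis of the target

Target 31 is a C30 triterpenoid triacetate built from two bicyclic halves, each a 2,2-dimethyloxepane (ring A, ring A') trans-fused to a cyclohexane (ring B, ring B'), and the halves are linked by the two-carbon tether C12–C12'. Each half is numbered O1, C2 (CMe2), C3 (CH–O), C4, C5, C6 (C–Me), C7 (CH–O) around the oxepane and C6–C7–C8–C9–C10 (Me, OAc)–C11 around the cyclohexane, with C12 on C11; primed locants belong to the half with the free C3' hydroxyl, and β is the face of the C6 methyl group. The ten stereocentres are all S except C10', which is R: in both halves the C6 methyl is β and axial, C7–H and C11–H are α (so C12 is equatorial) and the C3 oxygen is α. The halves differ only at C10, where the unprimed half has an axial β methyl and an equatorial α acetate and the primed half has the axial β acetate. Sensitive features are the two tertiary acetates, which eliminate easily, the tertiary ether carbons C2 and C2', and one secondary hydroxyl that must stay free next to a secondary acetate in the same environment. The difficulty lies in the near-twofold symmetry that is broken twice (C10 configuration, C3 acylation), in the quaternary C6 flanked by the stereocentres C7 and C11, and in a union at C12–C12' between two hindered carbons. The plan hinges on ring A, a seven-membered cyclic ether that holds the fully substituted ether carbon C2 and the quaternary C6: a cut at its C3–C4 bond leaves two monosubstituted alkene termini, so this bond can be formed as an alkene by metathesis, and the alkene then brings oxygen to C3.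

## Retrosynthetic reasoning

31 is traced to the benzyl ether alkene 30. One hydrogenation saturates C12=C12' and frees the C3' hydroxyl, so the only hydroxyl that must stay unacetylated is masked until the last step.

30 goes back through 29 and 28 to the β-acetoxy sulfone 27. The C10' acetate is added after removal of a silyl group, and the alkene comes from reductive elimination. C12–C12' is cut because it is the only bond whose cleavage gives two fragments of equal size that share one precursor. 27 arises, through the trilithium adduct 26, from the sulfone 19 as fragment 1 and the aldehyde 25 as fragment 2. The forward reaction must join two hindered carbons and, in the same flask, put acetyl groups on C3 and C10 of fragment 1.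

19 and 25 both come from the exocyclic enone 15, which carries the C10 carbonyl and the C11 methylene. For 19, conjugate addition places the sulfonyl group on C12 in 16, and the C10 ketone is then turned into the methylene compound 17, the epoxide 18 and finally the equatorial carbinol with an axial methyl group. For 25, the hydroxyl is benzylated in 20, a methyl nucleophile adds to the ketone from the equatorial side to give the axial carbinol 21, which is silylated to 22, and hydroboration through the alkylborane 23 turns the methylene into C12' with C11'–H α in 24. One ketone thus gives both C10 configurations by reversing the order in which oxygen and carbon arrive.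

15 is traced to the allylic alcohol 14 and the methylene compound 13. Allylic oxidation can only occur at C10, because C6 is quaternary. 13 comes from the epoxy alkene 12, the epoxy ketone 11 and the oxepene ketone 10. The ring alkene is epoxidised before the ketone is methylenated, and hydride opens the epoxide only after the ketone is gone, so no protecting group is needed.

10 is disconnected at C3=C4 to the diene 9; this is the key disconnection. The cut is made there because both alkene carbons are then monosubstituted termini and the two fully substituted carbons C2 and C6 are already in place. The forward reaction only has to close a seven-membered ring.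

9 is the tertiary allyl ether of the ketol 6 and is made with the imidate 8, which comes from the alcohol 7. 6 is the carbinol epimer of 4 and is reached through the ester 5. 4 comes from desymmetrising reduction of the dione 3, which is made from 1 and 2. The quaternary C6 and C7 are thus fixed by a known desymmetrisation before the ring is formed.

## Alternatives that were turned down

Alternative 1: Ring B' and ring A' would be cut together at C4'–C5' and C6'–C7', leading back to the 2,2-dimethylfuran-3-one A1, which carries on C7' a chain ending in an isopropenyl group. Irradiation would give the intramolecular [2+2] adduct A2, with ring B', a cyclobutane and the quaternary C6' formed at once. Cleavage of the strained C4'–C7' bond (donor oxygen on C7', acceptor carbonyl next to C4') would then enlarge the five-membered ring to ring A' with C3' as a carbonyl group.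
- For it: two carbon–carbon bonds, a ring and a quaternary centre arise in one step, C12' is already present as an acetoxymethyl group, and the C3' carbonyl is a handle for the carbinol. On bonds formed per step it is clearly stronger than the metathesis, which forms one bond and no stereocentre.
- Against it: C10' and C11' must be set on an open chain first, and the facial course at C6'/C7' depends on those remote centres. The fragmentation passes through an oxocarbenium carbon at C7' that must be reduced to the trans ring fusion without a clear bias. The C3' carbonyl must then be reduced in the right sense beside a gem-dimethyl group.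
- Comparison: the chosen route offers a ring fusion fixed before the key step and a ring size that cannot vary, at the cost of more functional-group steps afterwards.

Alternative 2: Ring B' would be cut at C6'–C11', giving the open-chain epoxy vinyl sulfone A3 (C6'–C7' epoxide, C2'/C3' diol as acetonide, C10' tertiary carbinol). The trivalent titanium reagent Cp2TiCl A4 would open the epoxide to the tertiary C6' radical, which adds 6-exo to C11' of the vinyl sulfone and gives the cyclohexanediol sulfone A5.
- For it: the quaternary C6', the C7' carbinol, C11' and a C12' sulfone ready for a Julia union arise in one step, and the C10' carbinol comes with the chain. It reaches the stage of the sulfone 19 much faster than the chosen route, which needs nine steps after its key step, and on this point it is stronger.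
- Against it: the radical closure must set the C6'/C7' and C10'/C11' relationships at once through a transition state with two fully substituted centres. More decisively, ring A' stays open and must later be closed by forming O1'–C2' at a tertiary carbon, where attack at C3' to a six-membered ring competes.
- Comparison: the chosen route makes the oxepane first, by a process that can give no other ring size.

Alternative 3: Cuts at C5'–C6' and C11'–C12' lead to the silyl-protected (R)-4-hydroxy-2,4-dimethylcyclohex-2-enone A6 and vinylene carbonate A7. Their intermolecular [2+2] photocycloaddition would give the cis-fused cyclobutane carbonate A8. Carbonate hydrolysis and glycol cleavage would then unmask formyl groups as C5' and C12', and C11' would have to be epimerised to the trans arrangement.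
- For it: the C10' carbinol is present from the start, the quaternary C6' is made in the key step, and C12' appears directly at the aldehyde level needed for the union. On these points it is shorter than the chosen route.
- Against it: face selectivity of an intermolecular enone photocycloaddition guided only by a C10' centre bearing methyl and silyloxy groups should be weak. The two formyl groups must be told apart, C7' must be reduced in the right sense, and three carbons plus a seven-membered ether closure are still needed for ring A'.
- Comparison: in the chosen route C5 and C11 differ in oxidation level from the outset (allyl against ketone), and ring A is complete right after the key step.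

Key step: step 7

Assumption (step 2): hydride is taken to enter the carbonyl of 3 on the face syn to the methyl group (anti to allyl), as is usual for 2-alkyl-2-methyl-1,3-diones, so the carbinol of 4 must be inverted. If the other diastereomer formed, the antipodal oxazaborolidine would give 6 directly and steps 3 and 4 would lapse.

## Route

Step 1
Reactants: 1 2-methylcyclohexane-1,3-dione; 2 allyl bromide
Product: 3 2-allyl-2-methylcyclohexane-1,3-dione
Conditions: NaOH (1 M aq), rt
Reagents that add atoms: none
Why: C-Alkylation of the stabilised enolate of a 2-alkyl-1,3-dione with an allylic halide in aqueous base is standard; the product is achiral.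

Step 2
Reactants: 3 2-allyl-2-methylcyclohexane-1,3-dione
Product: 4 (2R,3R)-2-allyl-3-hydroxy-2-methylcyclohexan-1-one (hydroxyl cis to allyl)
Conditions: (S)-2-methyl-CBS-oxazaborolidine ((S)-1-methyl-3,3-diphenyltetrahydro-1H,3H-pyrrolo[1,2-c][1,3,2]oxazaborole, 0.2 equiv), catecholborane, toluene, −78 °C
Reagents that add atoms: none
Why: Corey–Bakshi–Shibata desymmetrisation: the catalyst treats the quaternary carbon as the large carbonyl substituent and so fixes the carbinol as R, while hydride enters syn to the methyl group, which selects the enantiotopic carbonyl and places the hydroxyl cis to allyl. Catecholborane does not hydroborate the allyl group at this temperature.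

Step 3
Reactants: 4 (2R,3R)-2-allyl-3-hydroxy-2-methylcyclohexan-1-one
Product: 5 (1S,2R)-2-allyl-2-methyl-3-oxocyclohexyl 4-nitrobenzoate
Conditions: 4-nitrobenzoic acid, PPh3, DIAD, toluene, 0 °C → rt
Reagents that add atoms: 4-nitrobenzoic acid O=C(O)c1ccc(cc1)[N+](=O)[O-]
Why: Mitsunobu esterification inverts the carbinol by SN2 attack of the acidic carboxylate on the oxyphosphonium ion; the nucleophile enters on the methyl side of the neighbouring quaternary carbon, the less hindered of the two.

Step 4
Reactants: 5 (1S,2R)-2-allyl-2-methyl-3-oxocyclohexyl 4-nitrobenzoate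
Product: 6 (2R,3S)-2-allyl-3-hydroxy-2-methylcyclohexan-1-one (hydroxyl cis to methyl)
Conditions: K2CO3 (0.2 equiv), MeOH, 0 °C
Reagents that add atoms: none
Why: Transesterification of the electron-poor benzoate is fast at 0 °C, mild enough to avoid retro-aldol opening of the β-hydroxy ketone; the carbinol configuration is untouched.

Step 5
Reactants: 7 2-methylbut-3-en-2-ol
Product: 8 2-methylbut-3-en-2-yl 2,2,2-trichloroacetimidate
Conditions: Cl3CCN, DBU (0.1 equiv), CH2Cl2, 0 °C; used at once
Reagents that add atoms: trichloroacetonitrile N#CC(Cl)(Cl)Cl
Why: Base-catalysed addition of the alkoxide to trichloroacetonitrile (imidate formation); the reagent is kept cold and used directly so that the [3,3] shift to the allylic amide does not set in.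

Step 6
Reactants: 6 (2R,3S)-2-allyl-3-hydroxy-2-methylcyclohexan-1-one; 8 2-methylbut-3-en-2-yl 2,2,2-trichloroacetimidate
Product: 9 (2R,3S)-2-allyl-2-methyl-3-(2-methylbut-3-en-2-yloxy)cyclohexan-1-one
Conditions: CF3SO3H (0.05 equiv), cyclohexane–CH2Cl2, 0 °C
Reagents that add atoms: none
Why: Acid-catalysed trichloroacetimidate alkylation: protonation releases trichloroacetamide and the 1,1-dimethylallyl cation, which the secondary alcohol should trap at the tertiary terminus in the non-polar medium. C7 is not involved and keeps its configuration.

Step 7
Reactants: 9 (2R,3S)-2-allyl-2-methyl-3-(2-methylbut-3-en-2-yloxy)cyclohexan-1-one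
Product: 10 trans-fused 2,2,6-trimethyloxepene–cyclohexanone (C3=C4 alkene, C11 ketone, 6β-methyl, 7α-H)
Conditions: second-generation Grubbs catalyst (H2IMes)(PCy3)Cl2Ru=CHPh (5 mol %), CH2Cl2 (0.005 M), 40 °C
Reagents that add atoms: none
Why: Ring-closing olefin metathesis: the Ru=CHPh unit of the catalyst first exchanges with the less hindered allyl terminus, the new Ru=CH–CH2 alkylidene adds across the vinyl group of the tertiary allyl ether to a ruthenacyclobutane, and cycloreversion releases ethylene and the ring alkene. The closest known reaction type is the closure of 2,2-disubstituted oxepenes from dienes that pair an allyl group with a 1,1-dimethylallyl ether under this catalyst. Ring A closes as a seven-membered ring by joining C3 and C4, which become an endocyclic cis alkene. No stereocentre is formed; C6 and C7 are already set and cannot epimerise under the neutral conditions. The selectivity needed is cyclisation over cross-metathesis oligomerisation. The two methyl groups on C2 and the fully substituted C6 bias the chain toward a folded shape, and the trans allyl and ether substituents can both sit equatorial on the cyclohexanone, so the two termini are gauche and close. High dilution and loss of ethylene complete the bias. The ketone and the hindered ether oxygen should not interfere with the catalyst.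

Step 8
Reactants: 10 trans-fused 2,2,6-trimethyloxepene–cyclohexanone
Product: 11 3α,4α-epoxide of 10 (epoxide oxygen anti to the C6 methyl group, C11 ketone)
Conditions: dimethyldioxirane, acetone, 0 °C
Reagents that add atoms: dimethyldioxirane CC1(C)OO1
Why: Concerted oxygen transfer from the dioxirane to the cis alkene, with no Baeyer–Villiger attack on the ketone. The reagent should approach the convex α face of the chair-like oxepene, anti to the axial C6 methyl group, which fixes the future C3 oxygen as α.

Step 9
Reactants: 11 3α,4α-epoxy ketone
Product: 12 3α,4α-epoxy-11-methylene bicycle (exocyclic C11=C12)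
Conditions: Ph3PCH3Br, KOtBu, toluene, 80 °C
Reagents that add atoms: methyltriphenylphosphonium bromide C[P+](c1ccccc1)(c1ccccc1)c1ccccc1.[Br-]
Why: Wittig methylenation of a ketone with one quaternary α-carbon needs the ylide at elevated temperature; the hindered internal epoxide should be inert to it, and the only enolisable position (C10) carries no stereocentre.

Step 10
Reactants: 12 3α,4α-epoxy-11-methylene bicycle
Product: 13 3α-hydroxy-11-methylene bicycle (C3 S)
Conditions: LiAlH4, THF, 0 → 50 °C
Reagents that add atoms: none
Why: Hydride opens the epoxide by SN2 at C4, the carbon not flanked by the quaternary C2, so oxygen stays on C3 with its α configuration; the 1,1-disubstituted alkene does not react.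

Step 11
Reactants: 13 3α-hydroxy-11-methylene bicycle
Product: 14 3α,10-dihydroxy-11-methylene bicycle (C10 epimers)
Conditions: SeO2 (0.5 equiv), t-BuOOH, CH2Cl2, rt
Reagents that add atoms: selenium dioxide O=[Se]=O; tert-butyl hydroperoxide CC(C)(C)OO
Why: Selenium dioxide allylic oxidation (ene reaction, then [2,3]-sigmatropic shift) with the hydroperoxide as reoxidant; C10 is the only allylic position bearing hydrogen, and its configuration is irrelevant because it is oxidised next.

Step 12
Reactants: 14 3α,10-dihydroxy-11-methylene bicycle
Product: 15 3α-hydroxy-11-methylene-10-ketone (exocyclic enone)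
Conditions: MnO2, CH2Cl2, rt; used without storage
Reagents that add atoms: none
Why: MnO2 oxidises the allylic carbinol only and leaves the saturated C3 hydroxyl; the exocyclic alkene cannot move into the ring because C6 is quaternary.

Step 13
Reactants: 15 3α-hydroxy-11-methylene-10-ketone
Product: 16 3α-hydroxy-12-(phenylsulfonyl)-10-ketone (C11–H α, sulfonylmethyl equatorial)
Conditions: PhSO2Na, AcOH, THF–H2O, rt
Reagents that add atoms: sodium benzenesulfinate [Na+].[O-]S(=O)c1ccccc1
Why: Sulfa-Michael addition of the sulfinate through sulfur to the unhindered methylene terminus; C11 stays epimerisable next to the ketone and should settle with the sulfonylmethyl group equatorial (β), as in related decalones.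

Step 14
Reactants: 16 3α-hydroxy-12-(phenylsulfonyl)-10-ketone
Product: 17 3α-hydroxy-10-methylene-12-(phenylsulfonyl) bicycle
Conditions: Zn, CH2Br2, TiCl4, THF–CH2Cl2, 0 °C → rt
Reagents that add atoms: dibromomethane BrCBr
Why: Takai–Lombardo methylenation with the non-basic methylene reagent formed from Zn, CH2Br2 and TiCl4 converts the ketone without β-elimination of sulfinate or epimerisation at C11 and tolerates the free hydroxyl.

Step 15
Reactants: 17 3α-hydroxy-10-methylene-12-(phenylsulfonyl) bicycle
Product: 18 10α-spiro-epoxide (epoxide oxygen α, epoxide CH2 β) of 17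
Conditions: mCPBA, NaHCO3, CH2Cl2, 0 °C
Reagents that add atoms: 3-chloroperoxybenzoic acid OOC(=O)c1cccc(Cl)c1
Why: Peracid epoxidation of the exocyclic alkene from the equatorial α side, because the axial β approach is blocked by the syn-axial C6 methyl group; this places oxygen α and the methylene β at C10.

Step 16
Reactants: 18 10α-spiro-epoxide
Product: 19 fragment 1: 3α,10α-dihydroxy-10β-methyl-12-(phenylsulfonyl) bicycle
Conditions: LiBHEt3, THF, 0 °C → rt
Reagents that add atoms: none
Why: Hydride opens the spiro-epoxide at its primary carbon, which turns the β methylene into the axial methyl group and leaves the equatorial α tertiary alcohol; aryl alkyl sulfones are not reduced under these conditions.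

Step 17
Reactants: 15 3α-hydroxy-11-methylene-10-ketone
Product: 20 3α-benzyloxy-11-methylene-10-ketone
Conditions: BnOC(=NH)CCl3, CF3SO3H (0.1 equiv), CH2Cl2–cyclohexane, 0 °C
Reagents that add atoms: benzyl 2,2,2-trichloroacetimidate N=C(OCc1ccccc1)C(Cl)(Cl)Cl
Why: Acid-catalysed benzylation with the trichloroacetimidate avoids base, which the enone would not tolerate, and masks the hydroxyl that must end up free in the target.

Step 18
Reactants: 20 3α-benzyloxy-11-methylene-10-ketone
Product: 21 3α-benzyloxy-10β-hydroxy-10α-methyl-11-methylene bicycle
Conditions: MeLi, CeCl3, THF, −78 °C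
Reagents that add atoms: methyllithium [Li]C
Why: The reagent formed from MeLi and CeCl3 adds 1,2 to the enone; axial attack at C10 is barred by the syn-axial C6 methyl group, so methyl enters equatorially (α) and the hydroxyl becomes axial (β), the C10' configuration of this half.

Step 19
Reactants: 21 3α-benzyloxy-10β-hydroxy-10α-methyl-11-methylene bicycle
Product: 22 triethylsilyl ether of 21 (10β-OSiEt3)
Conditions: Et3SiOTf, 2,6-lutidine, CH2Cl2, −78 → 0 °C
Reagents that add atoms: triethylsilyl trifluoromethanesulfonate CC[Si](CC)(CC)OS(=O)(=O)C(F)(F)F
Why: Silylation of the tertiary alcohol with the silyl triflate and a hindered base; the ether prevents retro-aldol cleavage and proton transfer at the β-oxygenated aldehyde stage.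

Step 20
Reactants: 22 triethylsilyl ether of 21
Product: 24 3α-benzyloxy-10β-triethylsilyloxy-12-hydroxy bicycle (C11–H α), via alkylborane 23 (not isolated)
Conditions: BH3·THF, THF, 0 °C → rt; then NaOH, H2O2, 0 °C
Reagents that add atoms: hydrogen peroxide OO
Why: Hydroboration–oxidation: boron goes to the terminal carbon and hydrogen is delivered to C11 from the α face, because the β face is flanked by the axial C6 methyl and C10 silyloxy groups. This sets C11–H α with the hydroxymethyl group equatorial.

Step 21
Reactants: 24 3α-benzyloxy-10β-triethylsilyloxy-12-hydroxy bicycle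
Product: 25 fragment 2: 3α-benzyloxy-10β-triethylsilyloxy-12-aldehyde
Conditions: Dess–Martin periodinane, NaHCO3, CH2Cl2, rt
Reagents that add atoms: none
Why: Dess–Martin oxidation under buffered, non-epimerising conditions gives the aldehyde without touching the silyl or benzyl ether.

Step 22
Reactants: 19 fragment 1 (sulfone diol); 25 fragment 2 (aldehyde)
Product: 27 β-acetoxy sulfone (C3, C10 and C12' acetates, C12 phenylsulfonyl, C10' silyl ether, C3' benzyl ether; C12/C12' diastereomers), via trilithium Julia adduct 26 (not isolated)
Conditions: 19, n-BuLi (3.1 equiv), THF, −78 → −20 °C; 25, −78 °C; then Ac2O, DMAP (4-dimethylaminopyridine), −78 °C → rt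
Reagents that add atoms: acetic anhydride CC(=O)OC(C)=O
Why: Julia–Lythgoe addition: the trianion of 19 (two alkoxides and the α-sulfonyl carbanion) should add to the aldehyde at low temperature faster than it enolises it. Acetic anhydride then traps all three lithium alkoxides, giving the β-acetoxy sulfone and the C3 and C10 acetates together; the two new stereocentres are erased in the next step.

Step 23
Reactants: 27 β-acetoxy sulfone
Product: 28 (E)-C12=C12' alkene (C3 and C10 acetates, C10' silyl ether, C3' benzyl ether)
Conditions: Na(Hg) (6 %), Na2HPO4, MeOH–THF, −20 °C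
Reagents that add atoms: none
Why: Reductive elimination of the β-acetoxy sulfone by Na(Hg) (second half of the Julia–Lythgoe olefination) should give mainly the E alkene; the buffered cold medium spares the other acetates, and the alkene geometry does not matter.

Step 24
Reactants: 28 (E)-C12=C12' alkene silyl ether
Product: 29 C10'-tertiary alcohol (C3 and C10 acetates, C3' benzyl ether, C12=C12')
Conditions: HF·pyridine, THF, 0 °C → rt
Reagents that add atoms: none
Why: Fluoride cleaves the triethylsilyl ether; the buffered reagent should not touch acetates, the benzyl ether or the tertiary carbinol.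

Step 25
Reactants: 29 C10'-tertiary alcohol
Product: 30 triacetate benzyl ether alkene (C3, C10 and C10' acetates, C3' benzyl ether, C12=C12')
Conditions: Ac2O, DMAP, Et3N, CH2Cl2, 40 °C
Reagents that add atoms: acetic anhydride CC(=O)OC(C)=O
Why: Nucleophilic catalysis by DMAP acetylates the hindered axial tertiary alcohol on prolonged warming; the basic medium avoids ionisation and elimination.

Step 26
Reactants: 30 triacetate benzyl ether alkene
Product: 31 target (CNP0169816.2)
Conditions: H2 (1 atm), Pd/C, EtOAc, rt
Reagents that add atoms: none
Why: Heterogeneous hydrogenation saturates the 1,2-disubstituted alkene and hydrogenolyses the benzyl ether in one operation; no stereocentre is created, and low pressure with a short reaction time limits double-bond migration toward C11 or C11'.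

## Compound list

1 | 2-methylcyclohexane-1,3-dione | CC1C(=O)CCCC1=O | starting material
2 | allyl bromide | C=CCBr | starting material
3 | 2-allyl-2-methylcyclohexane-1,3-dione | C=CCC1(C)C(=O)CCCC1=O | intermediate
4 | (2R,3R)-2-allyl-3-hydroxy-2-methylcyclohexan-1-one (hydroxyl cis to allyl) | C=CC[C@]1(C)[C@H](O)CCCC1=O | intermediate
5 | (1S,2R)-2-allyl-2-methyl-3-oxocyclohexyl 4-nitrobenzoate | C=CC[C@]1(C)[C@@H](OC(=O)c2ccc(cc2)[N+](=O)[O-])CCCC1=O | intermediate
6 | (2R,3S)-2-allyl-3-hydroxy-2-methylcyclohexan-1-one (hydroxyl cis to methyl) | C=CC[C@]1(C)[C@@H](O)CCCC1=O | intermediate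
7 | 2-methylbut-3-en-2-ol | CC(C)(O)C=C | starting material
8 | 2-methylbut-3-en-2-yl 2,2,2-trichloroacetimidate | CC(C)(OC(=N)C(Cl)(Cl)Cl)C=C | intermediate
9 | (2R,3S)-2-allyl-2-methyl-3-(2-methylbut-3-en-2-yloxy)cyclohexan-1-one | C=CC[C@]1(C)[C@H](CCCC1=O)OC(C)(C)C=C | intermediate
10 | trans-fused 2,2,6-trimethyloxepene–cyclohexanone (C3=C4, C11 ketone, 6β-methyl, 7α-H) | CC1(C)C=CC[C@]2(C)[C@H](CCCC2=O)O1 | intermediate
11 | 3α,4α-epoxide of 10 | O1[C@H]2C[C@]3(C)[C@H](CCCC3=O)OC(C)(C)[C@@H]12 | intermediate
12 | 3α,4α-epoxy-11-methylene bicycle | O1[C@H]2C[C@]3(C)[C@H](CCCC3=C)OC(C)(C)[C@@H]12 | intermediate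
13 | 3α-hydroxy-11-methylene bicycle | O[C@H]1CC[C@]2(C)[C@H](CCCC2=C)OC1(C)C | intermediate
14 | 3α,10-dihydroxy-11-methylene bicycle (C10 epimers) | O[C@H]1CC[C@]2(C)[C@H](CCC(O)C2=C)OC1(C)C | intermediate
15 | 3α-hydroxy-11-methylene-10-ketone | O[C@H]1CC[C@]2(C)[C@H](CCC(=O)C2=C)OC1(C)C | intermediate
16 | 3α-hydroxy-12-(phenylsulfonyl)-10-ketone (C11–H α) | O[C@H]1CC[C@]2(C)[C@H](CCC(=O)[C@H]2CS(=O)(=O)c3ccccc3)OC1(C)C | intermediate
17 | 3α-hydroxy-10-methylene-12-(phenylsulfonyl) bicycle | O[C@H]1CC[C@]2(C)[C@H](CCC(=C)[C@H]2CS(=O)(=O)c3ccccc3)OC1(C)C | intermediate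
18 | 10α-spiro-epoxide of 17 | O[C@H]1CC[C@]2(C)[C@H](CC[C@]3(OC3)[C@H]2CS(=O)(=O)c4ccccc4)OC1(C)C | intermediate
19 | fragment 1: 3α,10α-dihydroxy-10β-methyl-12-(phenylsulfonyl) bicycle | O[C@H]1CC[C@]2(C)[C@H](CC[C@](C)(O)[C@H]2CS(=O)(=O)c3ccccc3)OC1(C)C | intermediate
20 | 3α-benzyloxy-11-methylene-10-ketone | c1ccccc1CO[C@H]2CC[C@]3(C)[C@H](CCC(=O)C3=C)OC2(C)C | intermediate
21 | 3α-benzyloxy-10β-hydroxy-10α-methyl-11-methylene bicycle | c1ccccc1CO[C@H]2CC[C@]3(C)[C@H](CC[C@@](C)(O)C3=C)OC2(C)C | intermediate
22 | triethylsilyl ether of 21 | c1ccccc1CO[C@H]2CC[C@]3(C)[C@H](CC[C@@](C)(O[Si](CC)(CC)CC)C3=C)OC2(C)C | intermediate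
23 | C12 alkylborane from 22 (C11–H α) | c1ccccc1CO[C@H]2CC[C@]3(C)[C@H](CC[C@@](C)(O[Si](CC)(CC)CC)[C@H]3CB)OC2(C)C | intermediate
24 | 3α-benzyloxy-10β-triethylsilyloxy-12-hydroxy bicycle | c1ccccc1CO[C@H]2CC[C@]3(C)[C@H](CC[C@@](C)(O[Si](CC)(CC)CC)[C@H]3CO)OC2(C)C | intermediate
25 | fragment 2: 3α-benzyloxy-10β-triethylsilyloxy-12-aldehyde | c1ccccc1CO[C@H]2CC[C@]3(C)[C@H](CC[C@@](C)(O[Si](CC)(CC)CC)[C@H]3C=O)OC2(C)C | intermediate
26 | trilithium Julia adduct (C3, C10 and C12' alkoxides, C12 phenylsulfonyl; C12/C12' diastereomers) | [Li+].[Li+].[Li+].[O-][C@H]1CC[C@]2(C)[C@H](CC[C@](C)([O-])[C@H]2C(S(=O)(=O)c3ccccc3)C([O-])[C@H]3[C@]4(C)CC[C@H](OCc5ccccc5)C(C)(C)O[C@H]4CC[C@@]3(C)O[Si](CC)(CC)CC)OC1(C)C | intermediate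
27 | β-acetoxy sulfone (C3, C10, C12' acetates; C10' silyl ether; C3' benzyl ether; C12/C12' diastereomers) | CC(=O)O[C@H]1CC[C@]2(C)[C@H](CC[C@](C)(OC(C)=O)[C@H]2C(S(=O)(=O)c3ccccc3)C(OC(C)=O)[C@H]3[C@]4(C)CC[C@H](OCc5ccccc5)C(C)(C)O[C@H]4CC[C@@]3(C)O[Si](CC)(CC)CC)OC1(C)C | intermediate
28 | (E)-C12=C12' alkene, C10' silyl ether | CC(=O)O[C@H]1CC[C@]2(C)[C@H](CC[C@](C)(OC(C)=O)[C@H]2/C=C/[C@H]3[C@]4(C)CC[C@H](OCc5ccccc5)C(C)(C)O[C@H]4CC[C@@]3(C)O[Si](CC)(CC)CC)OC1(C)C | intermediate
29 | (E)-C12=C12' alkene, C10' alcohol | CC(=O)O[C@H]1CC[C@]2(C)[C@H](CC[C@](C)(OC(C)=O)[C@H]2/C=C/[C@H]3[C@]4(C)CC[C@H](OCc5ccccc5)C(C)(C)O[C@H]4CC[C@@]3(C)O)OC1(C)C | intermediate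
30 | triacetate benzyl ether alkene | CC(=O)O[C@H]1CC[C@]2(C)[C@H](CC[C@](C)(OC(C)=O)[C@H]2/C=C/[C@H]3[C@]4(C)CC[C@H](OCc5ccccc5)C(C)(C)O[C@H]4CC[C@@]3(C)OC(C)=O)OC1(C)C | intermediate
31 | CNP0169816.2 | CC(=O)O[C@H]1CC[C@]2(C)[C@H](CC[C@](C)(OC(C)=O)[C@H]2CC[C@H]2[C@]3(C)CC[C@H](O)C(C)(C)O[C@H]3CC[C@@]2(C)OC(C)=O)OC1(C)C | target

## Step count and risks

Total: 26 steps. Longest linear sequence: 21 steps (steps 1–4, 6–12, 17–21, 22–26).

Least certain steps:

Step 7 (key step). Most likely failure: intermolecular metathesis at the unhindered allyl terminus (dimer and oligomer formation) outrunning closure onto the neopentyl-type vinyl group, or isomerisation of the allyl group by decomposed catalyst. Fallback, from 9 back to 10 by reductive carbonyl coupling instead of metathesis: ozonolysis with O3 in CH2Cl2–MeOH at −78 °C and Me2S work-up cuts both terminal alkenes and gives the keto dialdehyde F1. SmI2 in THF at −78 °C couples the two aldehydes, which react far faster than the hindered ketone, to the cis-3,4-dihydroxy oxepane ketone F2. Thiocarbonyldiimidazole converts this diol into the cyclic thiocarbonate F3, and Corey–Winter elimination with P(OMe)3 at 110 °C restores the C3=C4 alkene, that is 10.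

Step 22. Most likely failure: slow and reversible carbon–carbon bond formation, because both reacting carbons sit on a CH flanked by two fully substituted carbons; enolisation of the aldehyde (erosion of C11') and retro-addition on warming compete. Fallback, from 19 and 20 to 31 by conjugate addition at an unhindered carbon: the trianion of 19, made with n-BuLi in THF–DMPU at −78 °C, adds to the exposed methylene of enone 20 and gives the Michael adduct keto sulfone F4, whose C11' equilibrates to the equatorial epimer. MeLi/CeCl3 adds equatorially to the C10' ketone to give the tertiary alcohol sulfone F5. Na(Hg) in buffered MeOH removes the sulfonyl group and gives the triol benzyl ether F6. Ac2O/DMAP gives the saturated triacetate benzyl ether F7, and H2 over Pd/C frees the C3' hydroxyl to give 31.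

Step 6. Most likely failure: ionisation without capture, so that the allyl cation returns to the rearranged primary amide, loses a proton, or is trapped at its primary terminus by the hindered alcohol. Fallback, from 6 back to 9 through a propargylic cation that cannot rearrange in this way: 2-methylbut-3-yn-2-ol is converted with Cl3CCN and DBU into 2-methylbut-3-yn-2-yl 2,2,2-trichloroacetimidate F8. Acid-catalysed reaction with 6 gives the tertiary propargyl ether F9, and semihydrogenation under H2 over Lindlar catalyst (Pd/CaCO3 poisoned with Pb(OAc)2, quinoline) gives 9.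

Step 8. Most likely failure: poor or reversed facial selectivity, because the α face carries the pseudo-axial C2 methyl group while the β face carries the C6 methyl group. Fallback, from 10 back to 11, for the case that electrophiles prefer the β face: NBS in THF–H2O forms the bromonium ion on that face and water opens it at C4 from the α side to give the 3β-bromo-4α-hydroxy ketone F10. K2CO3 in MeOH then closes the α-epoxide 11 with inversion at C3.

Step 3. Most likely failure: elimination from the oxyphosphonium ion, or displacement too slow at the neopentyl-type carbinol. Fallback, from 3 directly to 6: desymmetrising reduction of 3 with a ketoreductase (NADPH, glucose/glucose dehydrogenase recycling) chosen from a panel for hydride delivery on the allyl face, so that enzyme control replaces the inversion; no new compound arises.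

Step 25. Most likely failure: no reaction at the hindered axial tertiary hydroxyl, or its ionisation and loss as an alkene. Fallback, from 20 back to 30, installing the acetate through the alkoxide at the fragment stage: MeLi/CeCl3 addition to 20 is quenched with Ac2O to give the tertiary allylic acetate F11. BH3·THF followed by NaBO3 gives the primary alcohol F12, and Dess–Martin oxidation gives the acetoxy aldehyde F13. Julia–Lythgoe addition of the trianion of 19 at −78 °C with Ac2O quench gives the tetraacetate β-acetoxy sulfone F14, and Na(Hg) gives 30.

## Further compounds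

F1 | step 7 | keto dialdehyde from ozonolysis of 9 | O=CC[C@]1(C)[C@H](CCCC1=O)OC(C)(C)C=O
F2 | step 7 | cis-3,4-dihydroxy oxepane ketone (facial mixture) | OC1C[C@]2(C)[C@H](CCCC2=O)OC(C)(C)C1O
F3 | step 7 | cyclic 3,4-thiocarbonate of F2 | S=C1OC2C[C@]3(C)[C@H](CCCC3=O)OC(C)(C)C2O1
F4 | step 22 | Michael adduct keto sulfone (C10' ketone, C12 phenylsulfonyl, C3' benzyl ether) | O[C@H]1CC[C@]2(C)[C@H](CC[C@](C)(O)[C@H]2C(S(=O)(=O)c3ccccc3)C[C@H]3[C@]4(C)CC[C@H](OCc5ccccc5)C(C)(C)O[C@H]4CCC3=O)OC1(C)C
F5 | step 22 | C10' tertiary alcohol sulfone | O[C@H]1CC[C@]2(C)[C@H](CC[C@](C)(O)[C@H]2C(S(=O)(=O)c3ccccc3)C[C@H]3[C@]4(C)CC[C@H](OCc5ccccc5)C(C)(C)O[C@H]4CC[C@@]3(C)O)OC1(C)C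
F6 | step 22 | triol benzyl ether with saturated tether | O[C@H]1CC[C@]2(C)[C@H](CC[C@](C)(O)[C@H]2CC[C@H]3[C@]4(C)CC[C@H](OCc5ccccc5)C(C)(C)O[C@H]4CC[C@@]3(C)O)OC1(C)C
F7 | step 22 | saturated triacetate benzyl ether | CC(=O)O[C@H]1CC[C@]2(C)[C@H](CC[C@](C)(OC(C)=O)[C@H]2CC[C@H]3[C@]4(C)CC[C@H](OCc5ccccc5)C(C)(C)O[C@H]4CC[C@@]3(C)OC(C)=O)OC1(C)C
F8 | step 6 | 2-methylbut-3-yn-2-yl 2,2,2-trichloroacetimidate | CC(C)(OC(=N)C(Cl)(Cl)Cl)C#C
F9 | step 6 | (2R,3S)-2-allyl-2-methyl-3-(2-methylbut-3-yn-2-yloxy)cyclohexan-1-one | C=CC[C@]1(C)[C@H](CCCC1=O)OC(C)(C)C#C
F10 | step 8 | 3β-bromo-4α-hydroxy oxepane ketone | Br[C@@H]1[C@@H](O)C[C@]2(C)[C@H](CCCC2=O)OC1(C)C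
F0 | step 3 | none | none
F11 | step 25 | 3α-benzyloxy-10β-acetoxy-10α-methyl-11-methylene bicycle | c1ccccc1CO[C@H]2CC[C@]3(C)[C@H](CC[C@@](C)(OC(C)=O)C3=C)OC2(C)C
F12 | step 25 | 3α-benzyloxy-10β-acetoxy-12-hydroxy bicycle | c1ccccc1CO[C@H]2CC[C@]3(C)[C@H](CC[C@@](C)(OC(C)=O)[C@H]3CO)OC2(C)C
F13 | step 25 | 3α-benzyloxy-10β-acetoxy-12-aldehyde | c1ccccc1CO[C@H]2CC[C@]3(C)[C@H](CC[C@@](C)(OC(C)=O)[C@H]3C=O)OC2(C)C
F14 | step 25 | tetraacetate β-acetoxy sulfone (C3, C10, C10', C12' acetates; C3' benzyl ether) | CC(=O)O[C@H]1CC[C@]2(C)[C@H](CC[C@](C)(OC(C)=O)[C@H]2C(S(=O)(=O)c3ccccc3)C(OC(C)=O)[C@H]3[C@]4(C)CC[C@H](OCc5ccccc5)C(C)(C)O[C@H]4CC[C@@]3(C)OC(C)=O)OC1(C)C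
A1 | alternative 1 | 2,2-dimethylfuran-3-one with the C8'–C11' chain and terminal isopropenyl group on C7' | CC1(C)OC(=CC1=O)CC[C@@](C)(OC(C)=O)[C@@H](COC(C)=O)C(C)=C
A2 | alternative 1 | tricyclic furanone–cyclobutane–cyclohexane photoadduct | CC1(C)O[C@@]23CC[C@@](C)(OC(C)=O)[C@@H](COC(C)=O)[C@]2(C)C[C@H]3C1=O
A3 | alternative 2 | open-chain C6'–C7' epoxide with C2'/C3' acetonide, C10' carbinol and (E)-vinyl phenyl sulfone | CC1(C)O[C@@H](CC[C@]2(C)O[C@H]2CC[C@@](C)(O)/C=C/S(=O)(=O)c2ccccc2)C(C)(C)O1
A4 | alternative 2 | bis(cyclopentadienyl)titanium chloride Cp2TiCl | [Cl-].[Ti+3].c1cc[cH-]c1.c1cc[cH-]c1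
A5 | alternative 2 | cyclohexane-7',10'-diol with C12' phenyl sulfone and acetonide side chain | CC1(C)O[C@@H](CC[C@]2(C)[C@@H](O)CC[C@@](C)(O)[C@H]2CS(=O)(=O)c2ccccc2)C(C)(C)O1
A6 | alternative 3 | (R)-4-(tert-butyldimethylsilyloxy)-2,4-dimethylcyclohex-2-en-1-one | O=C1CC[C@@](C)(O[Si](C)(C)C(C)(C)C)C=C1C
A7 | alternative 3 | vinylene carbonate | O=C1OC=CO1
A8 | alternative 3 | cis-fused cyclobutane carbonate photoadduct | O=C1CC[C@@](C)(O[Si](C)(C)C(C)(C)C)[C@@H]2[C@H]3OC(=O)O[C@H]3[C@]12C
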